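**Retrosynthetic overview** (locants are those of the target cyclopentane: C1 quaternary, C2 CH2OAr, C3 CH3, C4 ring CH2, C5 2-methylprop-1-enyl)
1. Ferulsinaic acid ⇐ Mitsunobu etherification with umbelliferone and Wittig olefination of a hydroxy aldehyde acid whose C5-formyl carbon and carboxyl carbon are the two ends of one cleaved C=C, so the cyclopentane is read as a 4,5-seco-cis-hydrindane.
2. That C=C is the silyl enol ether of a cis-7a-methylhydrindan-5-one (ozonolysis), built by Robinson annulation of but-3-en-2-one onto a cyclopentanone; this sets C1 (methyl cis to CH2O) and C5–H (cis ring fusion).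
3. Enabling feature: C5 lies between the only ring CH2 (C4) and the quaternary C1, so C4–C5–C1 is the α–C(=O)–α′ triad of a latent ketone, while C3(CH3)–C2(CH2O) is the β,α pair of crotonaldehyde.
4. The cyclopentanone therefore forms in one operation from crotonaldehyde and ethyl 4-bromo-3-oxopentanoate: the β-keto ester carbon (C4) adds to C3, and the enamine carbon (C2) alkylates the C–Br carbon (C1); the amine catalyst sets the absolute configuration.
5. Ring order: cyclopentane (step 1), temporary cyclohexenone (step 4, cleaved in step 7); the coumarin enters preformed.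

Key step: step 1

Remark: commercial (E)-crotonaldehyde and racemic 2 are assumed; the facial sense of the (S)-prolinol silyl ether is taken from its usual shielding model (attack anti to the CPh2OTMS group), and the mirror-image catalyst would be used if it proved opposite.

**Step 1**
Reactants: 1 (E)-but-2-enal (crotonaldehyde); 2 ethyl 4-bromo-3-oxopentanoate
Product: 4 ethyl (1S,2R,3R,4S)-3-formyl-2,4-dimethyl-5-oxocyclopentane-1-carboxylate, via Michael adduct 3 (not isolated)
Conditions: 1 (1.3 equiv), (S)-α,α-diphenylprolinol trimethylsilyl ether (20 mol%), 2,6-lutidine (1.1 equiv), CHCl3, 4 °C → rt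
Reagents that add atoms: none
Why: The amine condenses with 1 to an (E)-iminium ion whose β-carbon is attacked, on the face opposite the CPh2(OTMS) group, by the enol of 2 through its doubly activated C2 (first C–C bond; the methyl-bearing stereocentre is catalyst-controlled); the resulting enamine then displaces bromide from the α-bromo ketone carbon in a 5-exo-tet SN2 alkylation (second C–C bond, closing the cyclopentanone), and hydrolysis releases 4 and the catalyst. The closest known reaction type is the amine-catalysed domino Michael/α-alkylation of enals with 4-bromoacetoacetates to 3-formylcyclopentanones, here extended to a secondary bromide. The formyl-bearing centre should be set trans to its neighbours by the anti approach of the (E)-enamine and, being α to the aldehyde, by equilibration. The ester- and methyl-bearing ketone α-centres are epimerisable, should settle trans and carry nothing forward (the first is decarboxylated in step 3, the second becomes the quaternary carbon in step 4), so the racemic bromide centre of 2 is of no consequence. The step needs C- over O-alkylation and Michael addition at C2 of 2 rather than C4; the 1,3-dicarbonyl acidity of C2–H, the mild hindered base and the carbonyl activation of the C–Br bond should secure both.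

**Step 2**
Reactants: 4 ethyl (1S,2R,3R,4S)-3-formyl-2,4-dimethyl-5-oxocyclopentane-1-carboxylate
Product: 5 ethyl (1S,2R,3R,4S)-3-(hydroxymethyl)-2,4-dimethyl-5-oxocyclopentane-1-carboxylate
Conditions: NaBH(OAc)3 (1.5 equiv), CH2Cl2, 0 °C → rt
Reagents that add atoms: none
Why: Chemoselective hydride reduction: NaBH(OAc)3 should reduce the aldehyde but neither ketone nor ester, fixing the former formyl carbon (trans to both ring neighbours) as the CH2O branch, after which this centre can no longer epimerise.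

**Step 3**
Reactants: 5 ethyl (1S,2R,3R,4S)-3-(hydroxymethyl)-2,4-dimethyl-5-oxocyclopentane-1-carboxylate
Product: 7 (2S,3R,4S)-3-(hydroxymethyl)-2,4-dimethylcyclopentan-1-one, via β-keto acid 6 (not isolated)
Conditions: 2 M HCl, 1,4-dioxane, 90 °C
Reagents that add atoms: none
Why: Acid hydrolysis of the β-keto ester and thermal decarboxylation remove the activating group and leave the ring CH2; the C–CH3 (from crotonaldehyde) and C–CH2OH centres are not α to the ketone and cannot epimerise, while the enolisable methyl-bearing α-carbon is reset in step 4.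

**Step 4**
Reactants: 7 (2S,3R,4S)-3-(hydroxymethyl)-2,4-dimethylcyclopentan-1-one; 8 but-3-en-2-one (methyl vinyl ketone)
Product: 11 (1R,2S,7aS)-1-(hydroxymethyl)-2,7a-dimethyl-1,2,3,6,7,7a-hexahydro-5H-inden-5-one, via diketone 9 (not isolated), via ketol 10 (not isolated)
Conditions: 8 (1.5 equiv), KOH (0.3 equiv), MeOH, 0 °C → rt, then 65 °C
Reagents that add atoms: none
Why: Robinson annulation: under equilibrating base the more substituted enolate should add to butenone (Michael addition) anti to the neighbouring hydroxymethyl group, creating the quaternary carbon (methyl cis to CH2OH, chain trans), and intramolecular aldol condensation of the methyl ketone onto the ring carbonyl then closes the cyclohexenone.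

**Step 5**
Reactants: 11 (1R,2S,7aS)-1-(hydroxymethyl)-2,7a-dimethyl-1,2,3,6,7,7a-hexahydro-5H-inden-5-one
Product: 12 (1R,2S,3aS,7aR)-1-(hydroxymethyl)-2,7a-dimethyloctahydro-5H-inden-5-one (cis-fused)
Conditions: H2 (1 atm), 10% Pd/C, EtOAc, rt
Reagents that add atoms: none
Why: Heterogeneous hydrogenation of 7a-methylhydrindenones should deliver hydrogen to the ring-fusion carbon from the face of the angular methyl (cis-hydrindanone), here also the face away from the 2-methyl group and the one on which the hydroxymethyl group can anchor to the metal; this sets the future C5–H cis to the C1 methyl.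

**Step 6**
Reactants: 12 (1R,2S,3aS,7aR)-1-(hydroxymethyl)-2,7a-dimethyloctahydro-5H-inden-5-one
Product: 13 tert-butyl({(1R,2S,3aS,7aR)-5-[(tert-butyldimethylsilyl)oxy]-2,7a-dimethyl-2,3,3a,6,7,7a-hexahydro-1H-inden-1-yl}methoxy)dimethylsilane
Conditions: TBSOTf (2.4 equiv), Et3N (4 equiv), CH2Cl2, 0 °C → rt
Reagents that add atoms: tert-butyldimethylsilyl trifluoromethanesulfonate, CC(C)(C)[Si](C)(C)OS(=O)(=O)C(F)(F)F
Why: Silyl triflate/amine enolisation–silylation: a cis-fused hydrindan-5-one is expected to enolise toward C4, the methylene next to the ring-fusion CH (as A/B-cis 3-keto steroids enolise toward C4), and the primary alcohol is silylated in the same operation, protecting it for steps 7–9.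

**Step 7**
Reactants: 13 the bis-silyl compound of step 6
Product: 15 3-[(1S,2R,3S,5R)-2-{[(tert-butyldimethylsilyl)oxy]methyl}-5-formyl-1,3-dimethylcyclopentyl]propanoic acid, via silyl ester 14 (not isolated)
Conditions: O3, CH2Cl2, −78 °C; Me2S, −78 °C → rt; then THF/H2O, rt, work-up at pH 4
Reagents that add atoms: ozone, [O-][O+]=O
Why: Ozonolysis of the silyl enol ether should cleave C4=C5 into a ring-bound aldehyde (C4) and a silyl ester (C5) that hydrolyses to the acid on work-up, so the two termini differ in oxidation level; no stereocentre is touched, and the near-neutral work-up spares the aldehyde α-centre and the silyl ether.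

**Step 8**
Reactants: 15 3-[(1S,2R,3S,5R)-2-{[(tert-butyldimethylsilyl)oxy]methyl}-5-formyl-1,3-dimethylcyclopentyl]propanoic acid
Product: 16 methyl 3-[(1S,2R,3S,5R)-2-{[(tert-butyldimethylsilyl)oxy]methyl}-5-formyl-1,3-dimethylcyclopentyl]propanoate
Conditions: TMSCHN2 (1.2 equiv), MeOH/toluene (1:4), 0 °C
Reagents that add atoms: (trimethylsilyl)diazomethane, C[Si](C)(C)C=[N+]=[N-]
Why: O-Methylation of the carboxylic acid with (trimethylsilyl)diazomethane in methanol is fast at 0 °C and base-free, so the α-branched aldehyde should be neither epimerised nor homologated.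

**Step 9**
Reactants: 16 methyl 3-[(1S,2R,3S,5R)-2-{[(tert-butyldimethylsilyl)oxy]methyl}-5-formyl-1,3-dimethylcyclopentyl]propanoate
Product: 17 methyl 3-[(1R,2R,3S,5S)-2-{[(tert-butyldimethylsilyl)oxy]methyl}-1,3-dimethyl-5-(2-methylprop-1-en-1-yl)cyclopentyl]propanoate
Conditions: i-PrPPh3I (1.5 equiv), n-BuLi (1.4 equiv), THF, 0 °C; then 16, −78 → 0 °C
Reagents that add atoms: isopropyltriphenylphosphonium iodide, CC(C)[P+](c1ccccc1)(c1ccccc1)c1ccccc1.[I-]
Why: Wittig olefination: the non-stabilised isopropylidene ylide should attack the aldehyde far faster than the methyl ester and give the 2-methylprop-1-enyl group, and addition at −78 °C should outrun enolisation of the α-stereocentre.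

**Step 10**
Reactants: 17 methyl 3-[(1R,2R,3S,5S)-2-{[(tert-butyldimethylsilyl)oxy]methyl}-1,3-dimethyl-5-(2-methylprop-1-en-1-yl)cyclopentyl]propanoate
Product: 18 methyl 3-[(1R,2R,3S,5S)-2-(hydroxymethyl)-1,3-dimethyl-5-(2-methylprop-1-en-1-yl)cyclopentyl]propanoate
Conditions: HF·pyridine, THF, 0 °C → rt
Reagents that add atoms: none
Why: Fluoride-driven cleavage of the primary silyl ether under buffered conditions, which should leave the ester, the trisubstituted alkene and all stereocentres untouched.

**Step 11**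
Reactants: 18 methyl 3-[(1R,2R,3S,5S)-2-(hydroxymethyl)-1,3-dimethyl-5-(2-methylprop-1-en-1-yl)cyclopentyl]propanoate; 19 7-hydroxy-2H-chromen-2-one (umbelliferone)
Product: 20 methyl 3-[(1R,2R,3S,5S)-1,3-dimethyl-5-(2-methylprop-1-en-1-yl)-2-{[(2-oxo-2H-chromen-7-yl)oxy]methyl}cyclopentyl]propanoate
Conditions: 19 (1.2 equiv), PPh3 (1.5 equiv), DIAD (1.5 equiv), THF, 0 °C → rt
Reagents that add atoms: none
Why: Mitsunobu etherification: the primary alcohol is activated as its oxyphosphonium ion and displaced by the acidic 7-hydroxyl of umbelliferone (SN2 at CH2, no stereocentre involved), with the ester inert.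

**Step 12**
Reactants: 20 methyl 3-[(1R,2R,3S,5S)-1,3-dimethyl-5-(2-methylprop-1-en-1-yl)-2-{[(2-oxo-2H-chromen-7-yl)oxy]methyl}cyclopentyl]propanoate
Product: 22 ferulsinaic acid, 3-[(1R,2R,3S,5S)-1,3-dimethyl-5-(2-methylprop-1-en-1-yl)-2-{[(2-oxo-2H-chromen-7-yl)oxy]methyl}cyclopentyl]propanoic acid, via lithium carboxylate 21 (not isolated)
Conditions: LiOH (3 equiv), THF/MeOH/H2O, 0 °C → rt; then 1 M HCl to pH 2
Reagents that add atoms: lithium hydroxide, [Li+].[OH-]
Why: Saponification of the unhindered methyl ester; any coumarin lactone opened by hydroxide should re-close from the (Z)-coumarinate on acidification, and the ether, alkene and stereocentres are base-stable.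

**Compound list**
1 | (E)-but-2-enal (crotonaldehyde) | C/C=C/C=O | starting material
2 | ethyl 4-bromo-3-oxopentanoate (racemic) | CCOC(=O)CC(=O)C(C)Br | starting material
3 | ethyl 4-bromo-3-oxo-2-[(2R)-4-oxobutan-2-yl]pentanoate (open-chain Michael adduct, held as its enamine; C2 and C4 unfixed) | CCOC(=O)C(C(=O)C(C)Br)[C@H](C)CC=O | intermediate
4 | ethyl (1S,2R,3R,4S)-3-formyl-2,4-dimethyl-5-oxocyclopentane-1-carboxylate (all-trans; C1 and C4 epimerisable and inconsequential) | O=C1[C@@H](C(=O)OCC)[C@H](C)[C@@H](C=O)[C@@H]1C | intermediate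
5 | ethyl (1S,2R,3R,4S)-3-(hydroxymethyl)-2,4-dimethyl-5-oxocyclopentane-1-carboxylate | O=C1[C@@H](C(=O)OCC)[C@H](C)[C@@H](CO)[C@@H]1C | intermediate
6 | (1S,2R,3R,4S)-3-(hydroxymethyl)-2,4-dimethyl-5-oxocyclopentane-1-carboxylic acid | O=C1[C@@H](C(=O)O)[C@H](C)[C@@H](CO)[C@@H]1C | intermediate
7 | (2S,3R,4S)-3-(hydroxymethyl)-2,4-dimethylcyclopentan-1-one (C2 epimerisable) | O=C1C[C@H](C)[C@@H](CO)[C@@H]1C | intermediate
8 | but-3-en-2-one (methyl vinyl ketone) | CC(=O)C=C | starting material
9 | (2S,3R,4S)-3-(hydroxymethyl)-2,4-dimethyl-2-(3-oxobutyl)cyclopentan-1-one | O=C1C[C@H](C)[C@@H](CO)[C@]1(C)CCC(C)=O | intermediate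
10 | (1R,2S,3aR,7aS)-3a-hydroxy-1-(hydroxymethyl)-2,7a-dimethyloctahydro-5H-inden-5-one (cis-fused ketol) | O=C1C[C@]2(O)C[C@H](C)[C@@H](CO)[C@]2(C)CC1 | intermediate
11 | (1R,2S,7aS)-1-(hydroxymethyl)-2,7a-dimethyl-1,2,3,6,7,7a-hexahydro-5H-inden-5-one | O=C1C=C2C[C@H](C)[C@@H](CO)[C@]2(C)CC1 | intermediate
12 | (1R,2S,3aS,7aR)-1-(hydroxymethyl)-2,7a-dimethyloctahydro-5H-inden-5-one (cis-fused) | O=C1C[C@@H]2C[C@H](C)[C@@H](CO)[C@]2(C)CC1 | intermediate
13 | tert-butyl({(1R,2S,3aS,7aR)-5-[(tert-butyldimethylsilyl)oxy]-2,7a-dimethyl-2,3,3a,6,7,7a-hexahydro-1H-inden-1-yl}methoxy)dimethylsilane | CC(C)(C)[Si](C)(C)OC1=C[C@@H]2C[C@H](C)[C@@H](CO[Si](C)(C)C(C)(C)C)[C@]2(C)CC1 | intermediate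
14 | tert-butyldimethylsilyl 3-[(1S,2R,3S,5R)-2-{[(tert-butyldimethylsilyl)oxy]methyl}-5-formyl-1,3-dimethylcyclopentyl]propanoate | O=C[C@@H]1C[C@H](C)[C@@H](CO[Si](C)(C)C(C)(C)C)[C@]1(C)CCC(=O)O[Si](C)(C)C(C)(C)C | intermediate
15 | 3-[(1S,2R,3S,5R)-2-{[(tert-butyldimethylsilyl)oxy]methyl}-5-formyl-1,3-dimethylcyclopentyl]propanoic acid | O=C[C@@H]1C[C@H](C)[C@@H](CO[Si](C)(C)C(C)(C)C)[C@]1(C)CCC(=O)O | intermediate
16 | methyl 3-[(1S,2R,3S,5R)-2-{[(tert-butyldimethylsilyl)oxy]methyl}-5-formyl-1,3-dimethylcyclopentyl]propanoate | O=C[C@@H]1C[C@H](C)[C@@H](CO[Si](C)(C)C(C)(C)C)[C@]1(C)CCC(=O)OC | intermediate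
17 | methyl 3-[(1R,2R,3S,5S)-2-{[(tert-butyldimethylsilyl)oxy]methyl}-1,3-dimethyl-5-(2-methylprop-1-en-1-yl)cyclopentyl]propanoate | CC(C)=C[C@@H]1C[C@H](C)[C@@H](CO[Si](C)(C)C(C)(C)C)[C@]1(C)CCC(=O)OC | intermediate
18 | methyl 3-[(1R,2R,3S,5S)-2-(hydroxymethyl)-1,3-dimethyl-5-(2-methylprop-1-en-1-yl)cyclopentyl]propanoate | CC(C)=C[C@@H]1C[C@H](C)[C@@H](CO)[C@]1(C)CCC(=O)OC | intermediate
19 | 7-hydroxy-2H-chromen-2-one (umbelliferone) | Oc1ccc2ccc(=O)oc2c1 | starting material
20 | methyl 3-[(1R,2R,3S,5S)-1,3-dimethyl-5-(2-methylprop-1-en-1-yl)-2-{[(2-oxo-2H-chromen-7-yl)oxy]methyl}cyclopentyl]propanoate | CC(C)=C[C@@H]1C[C@H](C)[C@@H](COc2ccc3ccc(=O)oc3c2)[C@]1(C)CCC(=O)OC | intermediate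
21 | lithium 3-[(1R,2R,3S,5S)-1,3-dimethyl-5-(2-methylprop-1-en-1-yl)-2-{[(2-oxo-2H-chromen-7-yl)oxy]methyl}cyclopentyl]propanoate | CC(C)=C[C@@H]1C[C@H](C)[C@@H](COc2ccc3ccc(=O)oc3c2)[C@]1(C)CCC(=O)[O-].[Li+] | intermediate
22 | ferulsinaic acid, 3-[(1R,2R,3S,5S)-1,3-dimethyl-5-(2-methylprop-1-en-1-yl)-2-{[(2-oxo-2H-chromen-7-yl)oxy]methyl}cyclopentyl]propanoic acid | CC(C)=C[C@@H]1C[C@H](C)[C@@H](COc2ccc3ccc(=O)oc3c2)[C@]1(C)CCC(=O)O | target

**Totals**
Total step count: 12. Longest linear sequence: 12 steps (from 1 and 2 to 22); 8 and 19 enter as single building blocks.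

**Steps most likely to fail**

Step 1. The ring-closing alkylation at the secondary bromide may be too slow, so that the Michael adduct is diverted (O-alkylation to dihydrofurans, alkylation of the catalyst nitrogen, a second Michael addition) or facial control erodes. The fallback keeps the same two-bond event but runs it as a Michael/aldol domino, a reaction type known for 1,2-diones and enals under the same amine catalysis. It sets out from 1 and commercial butane-2,3-dione: the dione methyl carbon should add to the β-carbon to give (3R)-3-methyl-5,6-dioxoheptanal F1, whose enamine closes onto the distal carbonyl to give (1R,5S)-2-hydroxy-2,5-dimethyl-3-oxocyclopentane-1-carbaldehyde F2. TsOH in toluene dehydrates this β-hydroxy aldehyde to (5S)-2,5-dimethyl-3-oxocyclopent-1-ene-1-carbaldehyde F3, and Zn in AcOH reduces the doubly activated C=C to the all-trans (1R,2S,5S)-2,5-dimethyl-3-oxocyclopentane-1-carbaldehyde F4. NaBH(OAc)3 then gives 7, where the route is rejoined.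

Step 4. The Michael addition may occur at the methylene α-carbon instead of the hindered methine or syn to the hydroxymethyl group, and butenone may polymerise. The fallback fixes the site through the β-keto ester dianion, whose 1,3-dicarbonyl carbon is blocked as the first anion, and sets out from 5. TBSCl/imidazole gives ethyl (1S,2R,3R,4S)-3-{[(tert-butyldimethylsilyl)oxy]methyl}-2,4-dimethyl-5-oxocyclopentane-1-carboxylate F5. Its dianion (NaH, then n-BuLi, THF, 0 °C) should be alkylated at the γ-carbon, anti to the silyloxymethyl group, by 2-(2-bromoethyl)-2-methyl-1,3-dioxolane to give ethyl (1S,2R,3R,4S)-3-{[(tert-butyldimethylsilyl)oxy]methyl}-2,4-dimethyl-4-[2-(2-methyl-1,3-dioxolan-2-yl)ethyl]-5-oxocyclopentane-1-carboxylate F6. 2 M HCl in dioxane at 90 °C removes ketal, silyl ether and ester and decarboxylates the resulting 3-(hydroxymethyl)-2,4-dimethyl-5-oxo-4-(3-oxobutyl)cyclopentane-1-carboxylic acid F7 to the diketone 9, which is closed to 11 with KOH/MeOH as in step 4.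

Step 6. Enolisation may go away from the ring fusion (toward C6), which after ozonolysis would cut the wrong bond. The fallback makes the enol ether regiospecifically from the enone and sets out from 11. TBSCl/imidazole gives (1R,2S,7aS)-1-{[(tert-butyldimethylsilyl)oxy]methyl}-2,7a-dimethyl-1,2,3,6,7,7a-hexahydro-5H-inden-5-one F8. 1,4-Hydrosilylation with Et3SiH and catalytic RhCl(PPh3)3 should place hydrogen on the ring-fusion carbon (same face as in step 5) and leave the cis-fused triethylsilyl enol ether F9 with its double bond fixed between C4 and C5. Ozonolysis (O3; Me2S) and hydrolysis of the triethylsilyl ester F10 then give 15.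

**Further compounds**
F1 | step 1 | (3R)-3-methyl-5,6-dioxoheptanal | CC(=O)C(=O)C[C@H](C)CC=O
F2 | step 1 | (1R,5S)-2-hydroxy-2,5-dimethyl-3-oxocyclopentane-1-carbaldehyde (carbinol centre as formed) | O=C1C[C@H](C)[C@@H](C=O)C1(C)O
F3 | step 1 | (5S)-2,5-dimethyl-3-oxocyclopent-1-ene-1-carbaldehyde | O=C1C[C@H](C)C(C=O)=C1C
F4 | step 1 | (1R,2S,5S)-2,5-dimethyl-3-oxocyclopentane-1-carbaldehyde | O=C1C[C@H](C)[C@@H](C=O)[C@@H]1C
F5 | step 4 | ethyl (1S,2R,3R,4S)-3-{[(tert-butyldimethylsilyl)oxy]methyl}-2,4-dimethyl-5-oxocyclopentane-1-carboxylate | O=C1[C@@H](C(=O)OCC)[C@H](C)[C@@H](CO[Si](C)(C)C(C)(C)C)[C@@H]1C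
F6 | step 4 | ethyl (1S,2R,3R,4S)-3-{[(tert-butyldimethylsilyl)oxy]methyl}-2,4-dimethyl-4-[2-(2-methyl-1,3-dioxolan-2-yl)ethyl]-5-oxocyclopentane-1-carboxylate | O=C1[C@@H](C(=O)OCC)[C@H](C)[C@@H](CO[Si](C)(C)C(C)(C)C)[C@]1(C)CCC2(C)OCCO2
F7 | step 4 | (1S,2R,3R,4S)-3-(hydroxymethyl)-2,4-dimethyl-5-oxo-4-(3-oxobutyl)cyclopentane-1-carboxylic acid | O=C1[C@@H](C(=O)O)[C@H](C)[C@@H](CO)[C@]1(C)CCC(C)=O
F8 | step 6 | (1R,2S,7aS)-1-{[(tert-butyldimethylsilyl)oxy]methyl}-2,7a-dimethyl-1,2,3,6,7,7a-hexahydro-5H-inden-5-one | O=C1C=C2C[C@H](C)[C@@H](CO[Si](C)(C)C(C)(C)C)[C@]2(C)CC1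
F9 | step 6 | tert-butyl({(1R,2S,3aS,7aR)-2,7a-dimethyl-5-[(triethylsilyl)oxy]-2,3,3a,6,7,7a-hexahydro-1H-inden-1-yl}methoxy)dimethylsilane | CC[Si](CC)(CC)OC1=C[C@@H]2C[C@H](C)[C@@H](CO[Si](C)(C)C(C)(C)C)[C@]2(C)CC1
F10 | step 6 | triethylsilyl 3-[(1S,2R,3S,5R)-2-{[(tert-butyldimethylsilyl)oxy]methyl}-5-formyl-1,3-dimethylcyclopentyl]propanoate | O=C[C@@H]1C[C@H](C)[C@@H](CO[Si](C)(C)C(C)(C)C)[C@]1(C)CCC(=O)O[Si](CC)(CC)CC
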